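**Plan**

1. Numbering: C1 = benzoyl-bearing bridgehead; C2 and C4 = ketones flanking quaternary C3; C5 = geranyl-bearing bridgehead; C9 = ketone bridging C1 and C5; C6H2–C7H–C8Me2 = carbon bridge from C5 to C1; C10H2 on C7; C11H joins C10, C3 and C12; C12Me2; C13H(i-Pr); C14H2 back to C3.
2. Enabling feature: C5 lies between the C4 and C9 carbonyls (an acidic, soft β-diketone carbon) and C6 is a CH2 tied to C7. A π-allyl unit spread over C6–C7–C10 and hung on C1 through C8 therefore lets C5 close the C1–C9–C5–C6–C7–C8 ring of the bicyclo[3.3.1]nonane and leaves C7=C10 for the last ring.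
3. Cuts, last bond first: C10–C11 (radical closure of C11 onto the C7=C10 methylene); C5–C6 (palladium-catalysed allylic alkylation); C3–C14 and C3–C11 (Michael-initiated spiro-annulation with a chiral C11–C14 bromo aldehyde); C5–geranyl; C1–C8 (Claisen shift); C1–C2/C1–C9 (Claisen–Dieckmann ring synthesis from acetophenone and a ketal-masked 3-oxoglutarate).
4. Forward: trione ring with C4 masked as a dioxolane (so the O-allyl group can migrate only to C1) → quaternary C1 → C5 geranylation → spiro cyclopentane at C3 → bicyclo[3.3.1]nonane → homoadamantane cage.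
5. Stereochemistry: C13 from an Evans alkylation; C1 fixed by resolution of the first chiral ring intermediate; C3 by ring closure anti to the C1 tert-alkyl chain, which puts C11 on the face of that chain; C5 by the tether; C11 and C7 by the cage-held radical closure (C10 anti to isopropyl, hydrogen to the exo face of C7).
6. C11 carries a phenylselanyl group rather than an oxygen function: it enters in the ring-forming step, cannot set off retro-aldol cleavage next to the C2/C4 diketone, and is a direct radical precursor.

Key step: step 15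

Remark: enolised triones (8, 11, 13, 25–27) are drawn as one tautomer and 11 is achiral through fast tautomer exchange; the C11 configuration drawn for 27 and 28 is the expected major one and is erased when C11 becomes a radical in step 16; the enantiomer of 13 to be carried on is assigned by correlation with a later crystalline intermediate.

**Route**

Step 1
Reactants: 1 dimethyl 2-(propan-2-ylidene)propanedioate (dimethyl isopropylidenemalonate)
Product: 2 2-(propan-2-ylidene)propane-1,3-diol
Conditions: i-Bu2AlH (4.5 equiv), CH2Cl2, −78 °C to 0 °C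
Reagents that add atoms: none
Why: Both esters of the alkylidene malonate are reduced by 1,2-hydride addition to the allylic diol, the fully substituted β-carbon making conjugate reduction unfavourable (ester reduction with a dialkylaluminium hydride).

Step 2
Reactants: 2 2-(propan-2-ylidene)propane-1,3-diol
Product: 3 2-(hydroxymethyl)-3-methylbut-2-en-1-yl methyl carbonate
Conditions: ClCO2Me (0.5 equiv), pyridine, CH2Cl2, −20 °C; unreacted diol recycled
Reagents that add atoms: methyl chloroformate COC(=O)Cl
Why: Mono-acylation of a symmetrical diol with a chloroformate, held at the mono-carbonate by using the diol in excess; the carbonate is the later leaving group and keeps the side-chain oxygen from adding to the ring ketones in the steps between.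

Step 3
Reactants: 4 dimethyl 3-oxopentanedioate
Product: 5 dimethyl 2,2'-(1,3-dioxolane-2,2-diyl)diacetate
Conditions: HOCH2CH2OH, TsOH (cat.), toluene, reflux, Dean–Stark
Reagents that add atoms: ethane-1,2-diol OCCO
Why: Acid-catalysed ketalisation with azeotropic removal of water turns the future C4 carbonyl into an sp3 centre, so that the ring built from 5 can neither aromatise nor offer an enol other than the one at C1.

Step 4
Reactants: 5 dimethyl 2,2'-(1,3-dioxolane-2,2-diyl)diacetate; 6 acetophenone
Product: 8 benzoyl dione ketal (8-benzoyl-9-hydroxy-1,4-dioxaspiro[4.5]dec-8-en-7-one), via diketo ester 7 (not isolated)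
Conditions: 6 (2.2 equiv), LiN(SiMe3)2 (2.2 equiv), THF, −78 °C; add 5; −78 °C to 60 °C; aq. HCl, 0 °C
Reagents that add atoms: none
Why: Crossed Claisen condensation of the acetophenone enolate with one ester, then Dieckmann-type 6-exo-trig acylation of the resulting β-diketonate by the second ester, pulled forward by the very acidic 2-acyl-1,3-dione formed; with the ketone enolate as the strongest base present the esters are hardly deprotonated, which keeps β-elimination of the ketal oxygen in check.

Step 5
Reactants: 8 benzoyl dione ketal (8-benzoyl-9-hydroxy-1,4-dioxaspiro[4.5]dec-8-en-7-one); 3 2-(hydroxymethyl)-3-methylbut-2-en-1-yl methyl carbonate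
Product: 10 8-benzoyl-8-(3-{[(methoxycarbonyl)oxy]methyl}-2-methylbut-3-en-2-yl)-1,4-dioxaspiro[4.5]decane-7,9-dione, via allyl enol ether 9 (not isolated)
Conditions: PPh3, DIAD, THF, 0 °C to rt; then toluene, 110 °C
Reagents that add atoms: none
Why: Mitsunobu O-alkylation of the acidic triketone enol gives an allyl enol ether whose Claisen rearrangement ([3,3]) can end only at C1 (C3 and C5 are sp3 and C4 is masked; the ring-oxygen and benzoyl-oxygen ethers converge), forging the C1–C8 bond between two quaternary carbons and setting free the C7=C10 methylene next to the intact carbonate.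

Step 6
Reactants: 10 8-benzoyl-8-(3-{[(methoxycarbonyl)oxy]methyl}-2-methylbut-3-en-2-yl)-1,4-dioxaspiro[4.5]decane-7,9-dione
Product: 11 6-benzoyl-3-hydroxy-6-(3-{[(methoxycarbonyl)oxy]methyl}-2-methylbut-3-en-2-yl)cyclohex-2-ene-1,5-dione
Conditions: 1 M aq. HCl, THF, 40 °C
Reagents that add atoms: water O
Why: Acid hydrolysis of the dioxolane, driven by enolisation of the freed C4 ketone into a vinylogous acid; the carbonate, the 1,1-disubstituted alkene and the non-enolisable C1 centre should tolerate dilute aqueous acid.

Step 7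
Reactants: 11 6-benzoyl-3-hydroxy-6-(3-{[(methoxycarbonyl)oxy]methyl}-2-methylbut-3-en-2-yl)cyclohex-2-ene-1,5-dione; 12 geranyl bromide
Product: 13 (4S)-4-benzoyl-2-[(2E)-3,7-dimethylocta-2,6-dien-1-yl]-3-hydroxy-4-(3-{[(methoxycarbonyl)oxy]methyl}-2-methylbut-3-en-2-yl)cyclohex-2-ene-1,5-dione
Conditions: 12 (1.0 equiv), K2CO3 (1.1 equiv), H2O–THF, 0 °C to rt; then preparative HPLC on a chiral stationary phase (amylose tris(3,5-dimethylphenylcarbamate), hexane–i-PrOH–CF3CO2H)
Reagents that add atoms: none
Why: C-Allylation of the vinylogous acid anion in a water-rich medium (C over O) puts geranyl on one of the two equivalent methylenes, which makes C1 stereogenic; as nothing biases that choice the racemate is resolved on a chiral stationary phase and the (4S) enantiomer is carried on, which fixes the absolute configuration of C1.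

Step 8
Reactants: 14 (4S)-4-benzyl-1,3-oxazolidin-2-one; 15 3-methylbutanoyl chloride
Product: 16 (4S)-4-benzyl-3-(3-methylbutanoyl)-1,3-oxazolidin-2-one
Conditions: n-BuLi, THF, −78 °C; then 15, −78 °C to 0 °C
Reagents that add atoms: none
Why: N-Acylation of the lithiated oxazolidinone with the acid chloride prepares the Evans imide.

Step 9
Reactants: 16 (4S)-4-benzyl-3-(3-methylbutanoyl)-1,3-oxazolidin-2-one; 17 tert-butyl bromoacetate
Product: 18 tert-butyl (3S)-3-{[(4S)-4-benzyl-2-oxo-1,3-oxazolidin-3-yl]carbonyl}-4-methylpentanoate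
Conditions: NaN(SiMe3)2, THF, −78 °C; then 17
Reagents that add atoms: none
Why: Evans alkylation, in which the chelated Z-sodium enolate is alkylated on the face remote from the benzyl group; this sets the stereocentre that becomes C13.

Step 10
Reactants: 18 tert-butyl (3S)-3-{[(4S)-4-benzyl-2-oxo-1,3-oxazolidin-3-yl]carbonyl}-4-methylpentanoate
Product: 20 (4S)-4-(propan-2-yl)oxolan-2-one, via hydroxy ester 19 (not isolated)
Conditions: LiBH4, MeOH (1 equiv), Et2O, 0 °C; then TsOH (cat.), toluene, 80 °C
Reagents that add atoms: none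
Why: LiBH4 reduces the imide carbonyl selectively to the primary alcohol (the future C14–O) and releases the auxiliary, and acid then closes the γ-lactone with loss of tert-butanol; the C13 centre carries no acidifying group and is untouched.

Step 11
Reactants: 20 (4S)-4-(propan-2-yl)oxolan-2-one
Product: 22 (4R)-3,3-dimethyl-4-(propan-2-yl)oxolan-2-one, via monomethyl lactone 21 (not isolated)
Conditions: LiN(i-Pr)2, THF, −78 °C, then MeI; second cycle LiN(i-Pr)2, MeI, −78 °C to 0 °C
Reagents that add atoms: iodomethane CI
Why: Two lactone enolate methylations build the C12 gem-dimethyl group, the first methyl entering trans to the isopropyl group and the second erasing that centre; C13 is not enolisable.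

Step 12
Reactants: 22 (4R)-3,3-dimethyl-4-(propan-2-yl)oxolan-2-one
Product: 23 methyl (3R)-3-(bromomethyl)-2,2,4-trimethylpentanoate
Conditions: BBr3, CH2Cl2, 0 °C to rt; then MeOH, 0 °C
Reagents that add atoms: boron tribromide BrB(Br)Br; methanol CO
Why: BBr3 activates the lactone carbonyl and bromide opens the ring at the O–CH2 carbon (SN2 at C14), and methanolysis of the acyl–boron intermediate gives the ω-bromo methyl ester (lactone cleavage with a boron trihalide).

Step 13
Reactants: 23 methyl (3R)-3-(bromomethyl)-2,2,4-trimethylpentanoate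
Product: 24 (3R)-3-(bromomethyl)-2,2,4-trimethylpentanal
Conditions: i-Bu2AlH (1.1 equiv), CH2Cl2, −78 °C
Reagents that add atoms: none
Why: Low-temperature half-reduction of the hindered α,α-disubstituted ester stops at the aldehyde because the tetrahedral aluminium alkoxide survives until work-up; the primary bromide is inert.

Step 14
Reactants: 13 (4S)-4-benzoyl-2-[(2E)-3,7-dimethylocta-2,6-dien-1-yl]-3-hydroxy-4-(3-{[(methoxycarbonyl)oxy]methyl}-2-methylbut-3-en-2-yl)cyclohex-2-ene-1,5-dione; 24 (3R)-3-(bromomethyl)-2,2,4-trimethylpentanal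
Product: 27 spiro selenide (1S,3R,5S,9R)-9-benzoyl-7-[(2E)-3,7-dimethylocta-2,6-dien-1-yl]-8-hydroxy-9-(3-{[(methoxycarbonyl)oxy]methyl}-2-methylbut-3-en-2-yl)-2,2-dimethyl-1-(phenylselanyl)-3-(propan-2-yl)spiro[4.5]dec-7-ene-6,10-dione, via alkylidene trione 25 (not isolated), via selenide adduct 26 (not isolated)
Conditions: PhSeH (1.1 equiv), L-proline (20 mol%), CH2Cl2, rt; then Cs2CO3, DMF, 0 °C to rt
Reagents that add atoms: benzeneselenol [SeH]c1ccccc1
Why: Knoevenagel condensation at C3 (the only CH2 left between two carbonyls), conjugate addition of the selenol to the alkylidene-1,3-dione and 5-exo-tet C-alkylation of the resulting C3 enolate by C14–Br add up to a Michael-initiated ring closure; C14 should enter C3 on the face opposite the bulky C1 tert-alkyl chain (the benzoyl face), which sets C3 and places C11 cis to that chain as the cage later requires, while the phenylselanyl group on C11 is expected on the C4 side, away from the same chain (the selenol addition is reversible until the ring closes).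

Step 15
Reactants: 27 spiro selenide (1S,3R,5S,9R)-9-benzoyl-7-[(2E)-3,7-dimethylocta-2,6-dien-1-yl]-8-hydroxy-9-(3-{[(methoxycarbonyl)oxy]methyl}-2-methylbut-3-en-2-yl)-2,2-dimethyl-1-(phenylselanyl)-3-(propan-2-yl)spiro[4.5]dec-7-ene-6,10-dione
Product: 28 (1S,2'S,3S,4'R,5S)-1-benzoyl-5-[(2E)-3,7-dimethylocta-2,6-dien-1-yl]-3',3',8,8-tetramethyl-7-methylidene-2'-(phenylselanyl)-4'-(propan-2-yl)spiro[bicyclo[3.3.1]nonane-3,1'-cyclopentane]-2,4,9-trione
Conditions: Pd(PPh3)4 (5 mol%), THF, 50 °C
Reagents that add atoms: none
Why: Zerovalent palladium ionises the allylic carbonate with loss of CO2 to a 2-substituted π-allyl complex spanning C6–C7–C10 and methoxide, which deprotonates the C4/C9 enol. The soft C5 enolate (C3 is quaternary, so C5 is the only nucleophilic carbon) attacks an allyl terminus anti to the metal; both termini are CH2 groups and give the same product, the intramolecular counterpart of the Tsuji–Trost allylation of β-diketones and of the palladium-catalysed annulation of ketones with 2-methylenepropane-1,3-diyl diesters to bicyclo[3.3.1]nonanones. The six-membered ring C1–C9–C5–C6–C7–C8 closes in a 6-exo-tet-like manner (the breaking C6–Pd bond lies outside the new ring) and leaves C7=C10 exocyclic. C5 is the only new stereocentre and is dictated by C1, because the three-carbon tether from C1 reaches only one face of the planar C5 enolate. The step needs C- over O-allylation, and kinetically formed O-allyl enol ethers re-ionise under the catalyst and drain into the C-alkylated trione; quaternary C8 rules out β-hydride loss, and the trisubstituted geranyl alkenes and the alkyl phenyl selenide are not expected to engage the catalyst.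

Step 16
Reactants: 28 (1S,2'S,3S,4'R,5S)-1-benzoyl-5-[(2E)-3,7-dimethylocta-2,6-dien-1-yl]-3',3',8,8-tetramethyl-7-methylidene-2'-(phenylselanyl)-4'-(propan-2-yl)spiro[bicyclo[3.3.1]nonane-3,1'-cyclopentane]-2,4,9-trione
Product: 29 target CNP0155129.1 (cage trione with the C10–C11 bond closed)
Conditions: Bu3SnH (1.3 equiv, slow addition), AIBN (cat.), toluene, 85 °C
Reagents that add atoms: none
Why: In this tin hydride radical cyclisation the stannyl radical abstracts the phenylselanyl group and the C11 radical, held by the bicycle in contact with C10, should add 7-endo to the methylene terminus (giving the tertiary C7 radical) faster than it is reduced or undergoes 1,2-acyl shift; C10 bonds to C11 anti to the C13 isopropyl group (sets C11), and the caged C7 radical can take hydrogen from the stannane only on its exo face (sets C7).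

**Compound list**

1 | dimethyl 2-(propan-2-ylidene)propanedioate (dimethyl isopropylidenemalonate) | COC(=O)C(=C(C)C)C(=O)OC | starting material
2 | 2-(propan-2-ylidene)propane-1,3-diol | OCC(CO)=C(C)C | intermediate
3 | 2-(hydroxymethyl)-3-methylbut-2-en-1-yl methyl carbonate | COC(=O)OCC(CO)=C(C)C | intermediate
4 | dimethyl 3-oxopentanedioate | COC(=O)CC(=O)CC(=O)OC | starting material
5 | dimethyl 2,2'-(1,3-dioxolane-2,2-diyl)diacetate | COC(=O)CC1(CC(=O)OC)OCCO1 | intermediate
6 | acetophenone | CC(=O)c1ccccc1 | starting material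
7 | methyl 2-[2-(2,4-dioxo-4-phenylbutyl)-1,3-dioxolan-2-yl]acetate (formed in situ) | COC(=O)CC1(CC(=O)CC(=O)c2ccccc2)OCCO1 | intermediate
8 | 8-benzoyl-9-hydroxy-1,4-dioxaspiro[4.5]dec-8-en-7-one (enol of the 7,9-dione) | O=C1CC2(OCCO2)CC(O)=C1C(=O)c1ccccc1 | intermediate
9 | 8-benzoyl-9-[(2-{[(methoxycarbonyl)oxy]methyl}-3-methylbut-2-en-1-yl)oxy]-1,4-dioxaspiro[4.5]dec-8-en-7-one (formed in situ; the benzoyl-oxygen ether isomer rearranges alike) | O=C1CC2(OCCO2)CC(OCC(COC(=O)OC)=C(C)C)=C1C(=O)c1ccccc1 | intermediate
10 | 8-benzoyl-8-(3-{[(methoxycarbonyl)oxy]methyl}-2-methylbut-3-en-2-yl)-1,4-dioxaspiro[4.5]decane-7,9-dione | O=C1CC2(OCCO2)CC(=O)C1(C(=O)c1ccccc1)C(C)(C)C(=C)COC(=O)OC | intermediate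
11 | 6-benzoyl-3-hydroxy-6-(3-{[(methoxycarbonyl)oxy]methyl}-2-methylbut-3-en-2-yl)cyclohex-2-ene-1,5-dione (achiral by tautomer exchange) | O=C1CC(O)=CC(=O)C1(C(=O)c1ccccc1)C(C)(C)C(=C)COC(=O)OC | intermediate
12 | geranyl bromide, (2E)-1-bromo-3,7-dimethylocta-2,6-diene | CC(C)=CCC/C(C)=C/CBr | starting material
13 | (4S)-4-benzoyl-2-[(2E)-3,7-dimethylocta-2,6-dien-1-yl]-3-hydroxy-4-(3-{[(methoxycarbonyl)oxy]methyl}-2-methylbut-3-en-2-yl)cyclohex-2-ene-1,5-dione (C1 of the plan = ring C4) | CC(C)=CCC/C(C)=C/CC1=C(O)[C@@](C(=O)c2ccccc2)(C(C)(C)C(=C)COC(=O)OC)C(=O)CC1=O | intermediate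
14 | (4S)-4-benzyl-1,3-oxazolidin-2-one | O=C1OC[C@H](Cc2ccccc2)N1 | starting material
15 | 3-methylbutanoyl chloride | CC(C)CC(Cl)=O | starting material
16 | (4S)-4-benzyl-3-(3-methylbutanoyl)-1,3-oxazolidin-2-one | CC(C)CC(=O)N1[C@@H](Cc2ccccc2)COC1=O | intermediate
17 | tert-butyl bromoacetate | CC(C)(C)OC(=O)CBr | starting material
18 | tert-butyl (3S)-3-{[(4S)-4-benzyl-2-oxo-1,3-oxazolidin-3-yl]carbonyl}-4-methylpentanoate | CC(C)[C@H](CC(=O)OC(C)(C)C)C(=O)N1[C@@H](Cc2ccccc2)COC1=O | intermediate
19 | tert-butyl (3S)-3-(hydroxymethyl)-4-methylpentanoate (formed in situ) | CC(C)[C@H](CC(=O)OC(C)(C)C)CO | intermediate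
20 | (4S)-4-(propan-2-yl)oxolan-2-one | CC(C)[C@@H]1CC(=O)OC1 | intermediate
21 | (3R,4R)-3-methyl-4-(propan-2-yl)oxolan-2-one, trans (formed in situ) | CC(C)[C@@H]1[C@@H](C)C(=O)OC1 | intermediate
22 | (4R)-3,3-dimethyl-4-(propan-2-yl)oxolan-2-one | CC(C)[C@@H]1C(C)(C)C(=O)OC1 | intermediate
23 | methyl (3R)-3-(bromomethyl)-2,2,4-trimethylpentanoate | CC(C)[C@@H](CBr)C(C)(C)C(=O)OC | intermediate
24 | (3R)-3-(bromomethyl)-2,2,4-trimethylpentanal (C11 aldehyde, C12Me2, C13, C14–Br) | CC(C)[C@@H](CBr)C(C)(C)C=O | intermediate
25 | alkylidene trione: 13 condensed at C3 with 24 (C3=C11 double bond, geometry not fixed; C1 and C13 as in 13 and 24; formed in situ) | CC(C)=CCC/C(C)=C/CC1=C(O)[C@@](C(=O)c2ccccc2)(C(C)(C)C(=C)COC(=O)OC)C(=O)C(=CC(C)(C)[C@H](CBr)C(C)C)C1=O | intermediate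
26 | selenide adduct: 25 with PhSe added at C11 and H at C3 (C3 and C11 not fixed; formed in situ) | CC(C)=CCC/C(C)=C/CC1=C(O)[C@@](C(=O)c2ccccc2)(C(C)(C)C(=C)COC(=O)OC)C(=O)C(C([Se]c2ccccc2)C(C)(C)[C@H](CBr)C(C)C)C1=O | intermediate
27 | (1S,3R,5S,9R)-9-benzoyl-7-[(2E)-3,7-dimethylocta-2,6-dien-1-yl]-8-hydroxy-9-(3-{[(methoxycarbonyl)oxy]methyl}-2-methylbut-3-en-2-yl)-2,2-dimethyl-1-(phenylselanyl)-3-(propan-2-yl)spiro[4.5]dec-7-ene-6,10-dione (plan numbering: C1 R, C3 S, C11 S, C13 R; C8 chain cis to C11; SePh and i-Pr on the C4 side) | CC(C)=CCC/C(C)=C/CC1=C(O)[C@@](C(=O)c2ccccc2)(C(C)(C)C(=C)COC(=O)OC)C(=O)[C@]3(C[C@H](C(C)C)C(C)(C)[C@@H]3[Se]c4ccccc4)C1=O | intermediate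
28 | (1S,2'S,3S,4'R,5S)-1-benzoyl-5-[(2E)-3,7-dimethylocta-2,6-dien-1-yl]-3',3',8,8-tetramethyl-7-methylidene-2'-(phenylselanyl)-4'-(propan-2-yl)spiro[bicyclo[3.3.1]nonane-3,1'-cyclopentane]-2,4,9-trione (C11 = C2' endo, C14 = C5' exo) | CC(C)=CCC/C(C)=C/C[C@]12CC(=C)C(C)(C)[C@](C(=O)c3ccccc3)(C1=O)C(=O)[C@]4(C[C@H](C(C)C)C(C)(C)[C@@H]4[Se]c5ccccc5)C2=O | intermediate
29 | CNP0155129.1: bicyclo[3.3.1]nonane-2,4,9-trione (C1–C9) with 1-benzoyl, 5-[(2E)-3,7-dimethylocta-2,6-dien-1-yl] and 8,8-dimethyl groups, a C10H2–C11H bridge from C7 to C3, and a cyclopentane C3–C11–C12(Me2)–C13(i-Pr)–C14; plan numbering 1S,3S,5R,7R,11R,13R | CC(C)=CCC/C(C)=C/C[C@@]12C[C@H]3C[C@@H]4C(C)(C)[C@@H](C(C)C)C[C@]4(C1=O)C(=O)[C@@](C(=O)c1ccccc1)(C2=O)C3(C)C | target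

**Count and risks**

Total steps: 16. Longest linear sequence: 9 steps (steps 8–13, then 14–16).

Steps most likely to fail:

1. Step 16. The C11 radical may take hydrogen from the stannane before it reaches C10, or may attack a flanking C2/C4 carbonyl (Dowd–Beckwith-type 1,2-acyl shift), and the face on which C10 adds may not be fully controlled. The fallback sets out from 28 and removes the hydrogen donor from the ring-forming event. Irradiation of 28 with (Bu3Sn)2 and a little PhSeSePh in benzene should generate the C11 radical under non-reducing conditions; if it is trapped before cyclising it only returns to 28, while the cyclised C7 radical is captured by the diselenide to give the C7 phenylselenide F1. Reduction of F1 with Bu3SnH/AIBN then delivers hydrogen to the exo face of C7 and rejoins the route at 29. This fallback does not remove the acyl-shift pathway.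

2. Step 14. The condensation of the α-quaternary aldehyde with the hindered C3 methylene may stall, and the selenol addition may revert before the ring closes. The fallback sets out from 13 and separates bond formation from dehydration. The dianion of 13 (LiN(i-Pr)2, 2.1 equiv, THF, −78 °C) should add to 24 to give the aldol adduct F2; MsCl/Et3N then eliminates it to the alkylidene trione 25, where the route is rejoined (PhSeH, then Cs2CO3, to 27).

3. Step 15. The selenide may tie up the palladium catalyst, or the substrate may rest as an O-allylated enol ether. The fallback sets out from 13 and 24 and moves the selenium behind the palladium step. The condensation is run without selenol and 25 is isolated; Pd(PPh3)4 closes it to the bicyclic alkylidene trione F3; PhSeH/Cs2CO3 then adds at C11 and the C3 enolate is alkylated by C14–Br on the exo face of the bicycle (which also enforces C11 endo), rejoining the route at 28.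

**Further compounds**

F1 | step 16 | C7 phenylselenide of the cage (29 with PhSe in place of H at C7, exo) | CC(C)=CCC/C(C)=C/C[C@@]12C[C@@]3([Se]c5ccccc5)C[C@@H]4C(C)(C)[C@@H](C(C)C)C[C@]4(C1=O)C(=O)[C@@](C(=O)c1ccccc1)(C2=O)C3(C)C
F2 | step 14 | aldol adduct of 13 (at C3) with 24 (C11 carbinol; C3 and C11 not fixed) | CC(C)=CCC/C(C)=C/CC1=C(O)[C@@](C(=O)c2ccccc2)(C(C)(C)C(=C)COC(=O)OC)C(=O)C(C(O)C(C)(C)[C@H](CBr)C(C)C)C1=O
F3 | step 15 | bicyclic alkylidene trione (bicyclo[3.3.1]nonane-2,4,9-trione with C7 methylidene, C3=C11 alkylidene and C14–Br) | CC(C)=CCC/C(C)=C/C[C@]12CC(=C)C(C)(C)[C@](C(=O)c3ccccc3)(C1=O)C(=O)C(=CC(C)(C)[C@H](CBr)C(C)C)C2=O
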